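**Strategy**

The route rests on disconnecting ring A at C4a–C5 and building it last. Ring C is made first as an enantiopure 2,3-dihydropyran-4-one whose C8a side chain already holds C8, C7, C6 (with its 4-benzyloxybenzyl group) and C5 as a methyl β-keto ester. The key step exploits the fact that C4a–C5–C6–C7–C8–C8a of the phloroglucinol ring A is a folded 1,3,5-tricarbonyl array. One base-mediated Claisen closure from C4a onto the C5 ester, followed by enolisation, gives the aromatic ring with O1 already fixed on C8a, so the benzyl group can only sit at C6. C2 and C3, set by an anti glycolate aldol, are not touched.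

Key step: step 9

**Remarks**

- Flavonoid numbering (O1, C2, C3, C4, C4a, C5 to C8, C8a) is used for ring atoms in all intermediates.
- Assumption on the chemistry: the chlorotitanium enolate of 8 is taken to react in its sulfur-chelated form on the face away from the auxiliary benzyl group, so that the (S)-auxiliary gives the (2R,3R) anti adduct; if a test adduct shows the opposite sense, the (R)-auxiliary is used and nothing else changes.
- Enolates and other metal-bound forms of numbered compounds carry no number of their own.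
- Design of the key-step substrate: C5 is a methyl ester (exchange with methoxide is degenerate), the C2 oxygen is silylated only for the coupling, and the three remaining oxygens are benzyl ethers so that one hydrogenolysis finishes the synthesis.

**Route**

Step 1
Reactants: 1 methyl acetoacetate; 2 4-(benzyloxy)benzyl chloride
Product: 3 methyl 2-[4-(benzyloxy)benzyl]-3-oxobutanoate (racemic)
Conditions: NaH (1.05 equiv), 1 (1.5 equiv), THF, 0 °C; then 2, NaI (0.1 equiv), 0 → 50 °C
Reagents that add atoms: none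
Why: C-alkylation of the sodium enolate of a β-keto ester by a reactive benzylic chloride (acetoacetic ester alkylation), with excess 1 holding back dialkylation.

Step 2
Reactants: 3 methyl 2-[4-(benzyloxy)benzyl]-3-oxobutanoate; 4 N-methoxy-N-methylacetamide
Product: 5 methyl 2-[4-(benzyloxy)benzyl]-3,5-dioxohexanoate (racemic, largely enolised)
Conditions: LiN(i-Pr)2 (2.2 equiv), THF, −78 → 0 °C; then 4 (1.1 equiv), −78 → 0 °C; 1 M HCl
Reagents that add atoms: none
Why: Acylation of a β-keto ester dianion at its terminal carbon by a Weinreb amide, whose chelated tetrahedral adduct collapses only on work-up, so neither over-addition nor proton transfer to the product should interfere.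

Step 3
Reactants: 6 (S)-4-benzyl-1,3-oxazolidine-2-thione; 7 (benzyloxy)acetyl chloride
Product: 8 (S)-4-benzyl-3-[(benzyloxy)acetyl]-1,3-oxazolidine-2-thione
Conditions: Et3N (1.3 equiv), CH2Cl2, 0 °C → rt
Reagents that add atoms: none
Why: N-acylation of the oxazolidinethione by an acid chloride (loading of the chiral auxiliary).

Step 4
Reactants: 8 (S)-4-benzyl-3-[(benzyloxy)acetyl]-1,3-oxazolidine-2-thione; 9 4-(benzyloxy)benzaldehyde
Product: 10 (S)-4-benzyl-3-{(2R,3R)-2-(benzyloxy)-3-[4-(benzyloxy)phenyl]-3-hydroxypropanoyl}-1,3-oxazolidine-2-thione (anti adduct)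
Conditions: TiCl4 (1.1 equiv), i-Pr2NEt (1.1 equiv), CH2Cl2, −78 °C; then 9 (2 equiv) premixed with TiCl4 (2 equiv), −78 °C; aq. NH4Cl
Reagents that add atoms: none
Why: Titanium-mediated anti-selective glycolate aldol: the chlorotitanium (Z)-enolate of 8, held rigid by sulfur-to-titanium chelation, should be attacked on the face away from the auxiliary benzyl group by the TiCl4-bound aldehyde in an open transition state, so the auxiliary fixes C3 as R and the anti topology fixes C2 as R.

Step 5
Reactants: 10 anti aldol adduct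
Product: 11 (2R,3R)-2-(benzyloxy)-3-[4-(benzyloxy)phenyl]-3-hydroxy-N-methoxy-N-methylpropanamide
Conditions: MeNH(OMe)·HCl (3 equiv), imidazole (5 equiv), CH2Cl2, rt
Reagents that add atoms: N,O-dimethylhydroxylamine hydrochloride, CNOC.Cl
Why: The N-acyl oxazolidinethione is an activated amide that is displaced directly by N,O-dimethylhydroxylamine under imidazole buffering (aminolysis of the auxiliary), without hydroxyl protection and without epimerisation at the α-carbon, and auxiliary 6 is recovered.

Step 6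
Reactants: 11 hydroxy Weinreb amide
Product: 12 (2R,3R)-2-(benzyloxy)-3-[4-(benzyloxy)phenyl]-N-methoxy-N-methyl-3-[(triethylsilyl)oxy]propanamide
Conditions: Et3SiCl (1.3 equiv), imidazole (2.5 equiv), DMF, 0 °C → rt
Reagents that add atoms: chlorotriethylsilane, CC[Si](Cl)(CC)CC
Why: Imidazole-promoted silylation of the secondary alcohol (silyl ether protection) prevents retro-aldol cleavage in the strongly basic coupling, and the triethylsilyl group is chosen because dilute acid removes it in step 8.

Step 7
Reactants: 5 methyl 2-[4-(benzyloxy)benzyl]-3,5-dioxohexanoate; 12 silylated Weinreb amide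
Product: 13 methyl (8R,9R)-8-(benzyloxy)-2-[4-(benzyloxy)benzyl]-9-[4-(benzyloxy)phenyl]-3,5,7-trioxo-9-[(triethylsilyl)oxy]nonanoate (C2 epimers, enol tautomers)
Conditions: 5 (2 equiv), LiN(i-Pr)2 (6.1 equiv), THF, −78 → 0 °C; then 12 (1 equiv), −78 → −30 °C; AcOH, −78 °C
Reagents that add atoms: none
Why: Polyanion acylation of a 1,3,5-tricarbonyl compound: the 2,4,6-trianion of 5 adds through its terminal, most basic carbon to the Weinreb amide to form a chelated tetrahedral adduct that collapses only on the acidic quench; low temperature and excess trianion favour addition over α-deprotonation of 12, and the two stereocentres are not involved.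

Step 8
Reactants: 13 silylated triketo ester
Product: 15 methyl 2-[4-(benzyloxy)benzyl]-4-{(2R,3R)-3-(benzyloxy)-2-[4-(benzyloxy)phenyl]-4-oxo-3,4-dihydro-2H-pyran-6-yl}-3-oxobutanoate (epimers at C2 of the butanoate), via desilylated hydroxy triketo ester 14 (not isolated)
Conditions: TsOH·H2O (0.3 equiv), CH2Cl2/MeOH 4:1, 0 °C → rt; then evaporate, toluene, 4 Å MS, 40 °C
Reagents that add atoms: none
Why: Acidic methanolysis removes the silyl group, the freed C2 hydroxyl adds to the 1,5-related C8a carbonyl, and loss of water gives the conjugated dihydropyranone (cyclodehydration of a δ-hydroxy β-diketone); this six-membered closure should outrun 4-pyranone formation, no furanone can form because O3 is benzylated, any exocyclic enol ether isomer would give the same dienolate in step 9, and C2 and C3 take no part.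

Step 9
Reactants: 15 dihydropyranone β-keto ester
Product: 17 (2R,3R)-3-(benzyloxy)-6-[4-(benzyloxy)benzyl]-2-[4-(benzyloxy)phenyl]-5,7-dihydroxy-2,3-dihydro-4H-chromen-4-one, via ring-closed 4,5,7-trione tautomer 16 (not isolated)
Conditions: Mg(OMe)2 (4 equiv), MeOH/THF 1:1, 0 → 40 °C; then 1 M HCl, 0 °C
Reagents that add atoms: none
Why: Proposed new method: Mg(OMe)2 removes a C8 proton, which lies between the C7 ketone and the ring C vinylogous ester, and the resulting extended magnesium dienolate adds through C4a to the C5 methyl ester; loss of methoxide gives trione 16, and enolisation at C4a and C6 aromatises ring A to the 5,7-dihydroxy pattern. The closest known reaction type is the biomimetic Claisen cyclisation of 3,5,7-triketo esters to acylphloroglucinols under magnesium methoxide, transferred here to a triketone whose C8a oxygen is already tied up as the ring C enol ether. Ring A closes in a 6-(enolexo)-exo-trig mode, with magnesium expected to bridge O4 of the dienolate and the ester carbonyl, the two oxygens that end up in the 5-oxido-4-keto chelate of the product. No stereocentre is formed, and C2 and C3 should survive because in the reacting anion C4 is an enolate carbon, so the C3 proton is not activated for enolisation or for E1cB opening of ring C and C8a is shielded from conjugate addition of methoxide. The selectivity needed is C4a-to-C5 closure over aldol attack of C6 on C4 and over retro-Claisen methanolysis: attack at the deactivated C4 would create a quaternary C6 that cannot dehydrate and stays reversible, whereas the Claisen path is pulled forward by aromatisation, and the unproductive C6 enolate of the β-keto ester merely equilibrates with the C8 dienolate. Because O1 is bonded to C8a before the ring forms, the benzyl group can only end up at C6, and the methyl ester makes exchange with methoxide degenerate.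

Step 10
Reactants: 17 tri-O-benzyl dihydroflavonol
Product: 18 gericudranin E, (2R,3R)-3,5,7-trihydroxy-6-(4-hydroxybenzyl)-2-(4-hydroxyphenyl)-2,3-dihydro-4H-chromen-4-one
Conditions: H2 (1 atm), Pd(OH)2/C, EtOAc/MeOH 1:1, rt
Reagents that add atoms: none
Why: Heterogeneous palladium hydrogenolysis (global O-debenzylation) cleaves the two aryl benzyl ethers and the 3-O-benzyl ether under neutral conditions, while the diarylmethane CH2, the C4 ketone and the ring C C2–O1 bond are expected to stay intact, so the (2R,3R) centres pass unchanged into the target.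

**Compound list**

1 | methyl acetoacetate | COC(=O)CC(C)=O | starting material
2 | 4-(benzyloxy)benzyl chloride | ClCc1ccc(OCc2ccccc2)cc1 | starting material
3 | methyl 2-[4-(benzyloxy)benzyl]-3-oxobutanoate (racemic) | COC(=O)C(Cc1ccc(OCc2ccccc2)cc1)C(C)=O | intermediate
4 | N-methoxy-N-methylacetamide | CC(=O)N(C)OC | starting material
5 | methyl 2-[4-(benzyloxy)benzyl]-3,5-dioxohexanoate (racemic) | COC(=O)C(Cc1ccc(OCc2ccccc2)cc1)C(=O)CC(C)=O | intermediate
6 | (S)-4-benzyl-1,3-oxazolidine-2-thione | S=C1N[C@@H](Cc2ccccc2)CO1 | starting material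
7 | (benzyloxy)acetyl chloride | O=C(Cl)COCc1ccccc1 | starting material
8 | (S)-4-benzyl-3-[(benzyloxy)acetyl]-1,3-oxazolidine-2-thione | O=C(COCc1ccccc1)N1C(=S)OC[C@@H]1Cc1ccccc1 | intermediate
9 | 4-(benzyloxy)benzaldehyde | O=Cc1ccc(OCc2ccccc2)cc1 | starting material
10 | (S)-4-benzyl-3-{(2R,3R)-2-(benzyloxy)-3-[4-(benzyloxy)phenyl]-3-hydroxypropanoyl}-1,3-oxazolidine-2-thione | O=C([C@H](OCc1ccccc1)[C@H](O)c1ccc(OCc2ccccc2)cc1)N1C(=S)OC[C@@H]1Cc1ccccc1 | intermediate
11 | (2R,3R)-2-(benzyloxy)-3-[4-(benzyloxy)phenyl]-3-hydroxy-N-methoxy-N-methylpropanamide | CON(C)C(=O)[C@H](OCc1ccccc1)[C@H](O)c1ccc(OCc2ccccc2)cc1 | intermediate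
12 | (2R,3R)-2-(benzyloxy)-3-[4-(benzyloxy)phenyl]-N-methoxy-N-methyl-3-[(triethylsilyl)oxy]propanamide | CON(C)C(=O)[C@H](OCc1ccccc1)[C@H](O[Si](CC)(CC)CC)c1ccc(OCc2ccccc2)cc1 | intermediate
13 | methyl (8R,9R)-8-(benzyloxy)-2-[4-(benzyloxy)benzyl]-9-[4-(benzyloxy)phenyl]-3,5,7-trioxo-9-[(triethylsilyl)oxy]nonanoate (C2 epimers) | COC(=O)C(Cc1ccc(OCc2ccccc2)cc1)C(=O)CC(=O)CC(=O)[C@H](OCc1ccccc1)[C@H](O[Si](CC)(CC)CC)c1ccc(OCc2ccccc2)cc1 | intermediate
14 | methyl (8R,9R)-8-(benzyloxy)-2-[4-(benzyloxy)benzyl]-9-[4-(benzyloxy)phenyl]-9-hydroxy-3,5,7-trioxononanoate (C2 epimers) | COC(=O)C(Cc1ccc(OCc2ccccc2)cc1)C(=O)CC(=O)CC(=O)[C@H](OCc1ccccc1)[C@H](O)c1ccc(OCc2ccccc2)cc1 | intermediate (not isolated)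
15 | methyl 2-[4-(benzyloxy)benzyl]-4-{(2R,3R)-3-(benzyloxy)-2-[4-(benzyloxy)phenyl]-4-oxo-3,4-dihydro-2H-pyran-6-yl}-3-oxobutanoate (epimers at C2 of the butanoate) | O=C1C=C(CC(=O)C(Cc2ccc(OCc3ccccc3)cc2)C(=O)OC)O[C@H](c2ccc(OCc3ccccc3)cc2)[C@H]1OCc1ccccc1 | intermediate
16 | (2R,3R)-3-(benzyloxy)-6-[4-(benzyloxy)benzyl]-2-[4-(benzyloxy)phenyl]-2,3-dihydro-4H-chromene-4,5,7(4aH,6H)-trione (C4a and C6 epimers) | O=C1C2C(=O)C(Cc3ccc(OCc4ccccc4)cc3)C(=O)C=C2O[C@H](c2ccc(OCc3ccccc3)cc2)[C@H]1OCc1ccccc1 | intermediate (not isolated)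
17 | (2R,3R)-3-(benzyloxy)-6-[4-(benzyloxy)benzyl]-2-[4-(benzyloxy)phenyl]-5,7-dihydroxy-2,3-dihydro-4H-chromen-4-one | O=C1c2c(cc(O)c(Cc3ccc(OCc4ccccc4)cc3)c2O)O[C@H](c2ccc(OCc3ccccc3)cc2)[C@H]1OCc1ccccc1 | intermediate
18 | gericudranin E, (2R,3R)-3,5,7-trihydroxy-6-(4-hydroxybenzyl)-2-(4-hydroxyphenyl)-2,3-dihydro-4H-chromen-4-one | O=C1c2c(cc(O)c(Cc3ccc(O)cc3)c2O)O[C@H](c2ccc(O)cc2)[C@H]1O | target

**Totals and risks**

Total step count: 10 steps.
Longest linear sequence: 8 steps (steps 3 to 10, from 6 and 7).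

Steps most likely to fail:

1. Step 9 (key step). The dienolate may fail to close onto the ester: the unproductive β-keto ester chelate, conjugate addition of methoxide at C8a, or base-induced opening of ring C could outrun the Claisen closure, costing material or the C2/C3 configuration.
   Fallback (known chemistry; ring A is bought ready-made and ring C is closed last): it sets out from 2 and 9 and returns to the route at 18. Commercial 2',4',6'-trihydroxyacetophenone is C-benzylated with 2 (aq. KOH/dioxane, 0 °C → rt) to 1-{3-[4-(benzyloxy)benzyl]-2,4,6-trihydroxyphenyl}ethanone F1. MOMCl/i-Pr2NEt (2.1 equiv, CH2Cl2, 0 °C) should protect the two unhindered hydroxyls to give 1-{3-[4-(benzyloxy)benzyl]-2-hydroxy-4,6-bis(methoxymethoxy)phenyl}ethanone F2. BnBr/K2CO3 (DMF, 60 °C) then caps the hindered hydroxyl next to the benzyl substituent to give 1-{2-(benzyloxy)-3-[4-(benzyloxy)benzyl]-4,6-bis(methoxymethoxy)phenyl}ethanone F3. This pattern fixes the regiochemistry, because only the acid-labile oxygen flanked by C–H can later become O1. Claisen–Schmidt condensation of F3 with 9 (KOH, EtOH/THF) gives the (E)-chalcone F4. Juliá–Colonna epoxidation (poly-L-leucine, urea–H2O2, DBU, THF) should give the (2R,3S)-epoxy ketone F5. HCl in MeOH/THF (50 °C) removes both methoxymethyl groups, and the freed ortho phenol opens the epoxide at the benzylic carbon with inversion to give (2R,3R)-5-(benzyloxy)-6-[4-(benzyloxy)benzyl]-2-[4-(benzyloxy)phenyl]-3,7-dihydroxy-2,3-dihydro-4H-chromen-4-one F6. Hydrogenolysis under the conditions of step 10 then gives 18.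

2. Step 7. The polyanion may deprotonate 12 at its α-carbon, with β-elimination of the silyloxy group, or may acylate incompletely.
   Fallback (aldol addition plus oxidation in place of acylation): it sets out from 12 and returns at 13. i-Bu2AlH (THF, −78 °C) reduces 12 to (2R,3R)-2-(benzyloxy)-3-[4-(benzyloxy)phenyl]-3-[(triethylsilyl)oxy]propanal F7. The trianion of 5 (LiN(i-Pr)2, 3 equiv per 5) adds to this far more electrophilic aldehyde at −78 °C to give the 7-hydroxy-3,5-dioxo ester F8 as a mixture of carbinol epimers. Dess–Martin periodinane (NaHCO3, CH2Cl2) oxidises the carbinol to 13.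

3. Step 4. The electron-rich aldehyde may give poor anti/syn or facial selectivity, and the titanium benzylic alkoxide may ionise under excess TiCl4.
   Fallback (chiral Lewis acid control on an achiral enol silane instead of an auxiliary-bound titanium enolate): it sets out from 7 and 9 and returns at 11. Chloride 7 is converted with ethanethiol and Et3N (CH2Cl2, 0 °C) into S-ethyl 2-(benzyloxy)ethanethioate F9, and LiN(i-Pr)2/Me3SiCl (THF, −78 °C) gives (Z)-2-(benzyloxy)-1-(ethylsulfanyl)-1-[(trimethylsilyl)oxy]ethene F10. An asymmetric Mukaiyama aldol with 9 is then run with Sn(OTf)2, a proline-derived chiral diamine of the 1-alkyl-2-(aminomethyl)pyrrolidine type and Bu2Sn(OAc)2 (CH2Cl2, −78 °C). This variant is anti-selective for α-benzyloxy enol silanes, and the diamine enantiomer is chosen for the (2R,3R) series, to give S-ethyl (2R,3R)-2-(benzyloxy)-3-[4-(benzyloxy)phenyl]-3-hydroxypropanethioate F11. MeNH(OMe)·HCl/i-PrMgCl (THF, −20 °C) converts the thioester into 11.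

**Further compounds**

F1 | step 9 | 1-{3-[4-(benzyloxy)benzyl]-2,4,6-trihydroxyphenyl}ethanone | CC(=O)c1c(O)cc(O)c(Cc2ccc(OCc3ccccc3)cc2)c1O
F2 | step 9 | 1-{3-[4-(benzyloxy)benzyl]-2-hydroxy-4,6-bis(methoxymethoxy)phenyl}ethanone | CC(=O)c1c(OCOC)cc(OCOC)c(Cc2ccc(OCc3ccccc3)cc2)c1O
F3 | step 9 | 1-{2-(benzyloxy)-3-[4-(benzyloxy)benzyl]-4,6-bis(methoxymethoxy)phenyl}ethanone | CC(=O)c1c(OCOC)cc(OCOC)c(Cc2ccc(OCc3ccccc3)cc2)c1OCc1ccccc1
F4 | step 9 | (E)-1-{2-(benzyloxy)-3-[4-(benzyloxy)benzyl]-4,6-bis(methoxymethoxy)phenyl}-3-[4-(benzyloxy)phenyl]prop-2-en-1-one | O=C(/C=C/c1ccc(OCc2ccccc2)cc1)c1c(OCOC)cc(OCOC)c(Cc2ccc(OCc3ccccc3)cc2)c1OCc1ccccc1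
F5 | step 9 | {2-(benzyloxy)-3-[4-(benzyloxy)benzyl]-4,6-bis(methoxymethoxy)phenyl}{(2R,3S)-3-[4-(benzyloxy)phenyl]oxiran-2-yl}methanone | O=C([C@@H]1O[C@H]1c1ccc(OCc2ccccc2)cc1)c1c(OCOC)cc(OCOC)c(Cc2ccc(OCc3ccccc3)cc2)c1OCc1ccccc1
F6 | step 9 | (2R,3R)-5-(benzyloxy)-6-[4-(benzyloxy)benzyl]-2-[4-(benzyloxy)phenyl]-3,7-dihydroxy-2,3-dihydro-4H-chromen-4-one | O=C1c2c(cc(O)c(Cc3ccc(OCc4ccccc4)cc3)c2OCc2ccccc2)O[C@H](c2ccc(OCc3ccccc3)cc2)[C@H]1O
F7 | step 7 | (2R,3R)-2-(benzyloxy)-3-[4-(benzyloxy)phenyl]-3-[(triethylsilyl)oxy]propanal | O=C[C@H](OCc1ccccc1)[C@H](O[Si](CC)(CC)CC)c1ccc(OCc2ccccc2)cc1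
F8 | step 7 | methyl 8-(benzyloxy)-2-[4-(benzyloxy)benzyl]-9-[4-(benzyloxy)phenyl]-7-hydroxy-3,5-dioxo-9-[(triethylsilyl)oxy]nonanoate, C8 and C9 configured as in 13, both C7 epimers | COC(=O)C(Cc1ccc(OCc2ccccc2)cc1)C(=O)CC(=O)CC(O)[C@H](OCc1ccccc1)[C@H](O[Si](CC)(CC)CC)c1ccc(OCc2ccccc2)cc1
F9 | step 4 | S-ethyl 2-(benzyloxy)ethanethioate | CCSC(=O)COCc1ccccc1
F10 | step 4 | (Z)-2-(benzyloxy)-1-(ethylsulfanyl)-1-[(trimethylsilyl)oxy]ethene | CCS/C(O[Si](C)(C)C)=C\OCc1ccccc1
F11 | step 4 | S-ethyl (2R,3R)-2-(benzyloxy)-3-[4-(benzyloxy)phenyl]-3-hydroxypropanethioate | CCSC(=O)[C@H](OCc1ccccc1)[C@H](O)c1ccc(OCc2ccccc2)cc1
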